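The C1–C2 bond of ring A is the one on which everything rests. C1 is the quaternary carbon bearing methyl and prenyl, and C2 is the carbonyl carbon next to the bridge-bearing C3. C1 lies between the carbonyl carbons C2 and C6, and C2 leads through C3 and the bridge CH2 to C8 of chromene ring B, so C1–C2 is an oxidised aldol bond. One TiCl4 Mukaiyama aldol joins an E-configured, fully substituted O-silyl ketene aminal of an (S)-4-benzyloxazolidinone imide (methyl and prenyl on the nucleophilic carbon) to a silyl-protected 3-(chromen-8-yl)propanal. This sets the quaternary centre and attaches ring B with its bridge carbon. C4–C5 is added afterwards and ring A is closed on the imide carbonyl C6.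

Key step: step 10

Assumption: in the open transition state the aldehyde attacks the face of the ketene aminal carbon remote from the benzyl group of the twisted oxazolidinone (the face of its carbamate carbonyl); with the (S)-auxiliary and the E isomer this gives the R quaternary centre of the target, and if the sense proved opposite the (R)-auxiliary would be used with nothing else changed.

Notation: ring A atoms are C1 (quaternary carbon with methyl and prenyl), C2 (carbonyl/enol carbon between C1 and C3), C3 (carries the bridge CH2), C4 (ring carbonyl carbon), C5 (carries the isobutyryl group), C6 (enol carbon between C5 and C1); ring B is the benzene ring of the chromene, with chromene numbering; ArTBS = 5,7-bis(tert-butyldimethylsilyloxy)-2,2-dimethyl-6-(2-methylpropanoyl)-2H-chromen-8-yl.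

**Ketene aminal arm**

Step 1
Reactants: 1 ethynyltrimethylsilane; 2 prenyl bromide (1-bromo-3-methylbut-2-ene)
Product: 4 trimethyl(5-methylhex-4-en-1-yn-1-yl)silane, via alkynylmagnesium bromide 3 (not isolated)
Conditions: EtMgBr, THF, 0 °C to rt; then CuBr·SMe2 (5 mol%), 2, rt to 45 °C
Reagents that add atoms: none
Why: Copper-catalysed coupling of an alkynyl Grignard reagent with a primary allylic bromide should occur at the unhindered CH2 terminus (SN2 sense) and give the skipped enyne, the silyl cap preventing double alkylation and base-induced isomerisation.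

Step 2
Reactants: 4 trimethyl(5-methylhex-4-en-1-yn-1-yl)silane
Product: 5 1-bromo-5-methylhex-4-en-1-yne
Conditions: NBS, AgNO3 (10 mol%), acetone, rt, dark
Reagents that add atoms: N-bromosuccinimide, O=C1CCC(=O)N1Br
Why: Silver-catalysed bromodesilylation proceeds through a silver acetylide that NBS brominates much faster than it attacks the trisubstituted alkene, so the prenyl group should survive.

Step 3
Reactants: 5 1-bromo-5-methylhex-4-en-1-yne; 6 (S)-4-benzyloxazolidin-2-one
Product: 7 (S)-4-benzyl-3-(5-methylhex-4-en-1-yn-1-yl)oxazolidin-2-one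
Conditions: CuSO4·5H2O (10 mol%), 1,10-phenanthroline (20 mol%), K3PO4, toluene, 75 °C
Reagents that add atoms: none
Why: Copper-catalysed N-alkynylation of an oxazolidinone with a bromoalkyne (ynamide coupling) is general for this auxiliary, and the weak heterogeneous phosphate base should leave the skipped enyne and the stereocentre untouched.

Step 4
Reactants: 7 (S)-4-benzyl-3-(5-methylhex-4-en-1-yn-1-yl)oxazolidin-2-one; 8 methylmagnesium bromide
Product: 11 (S)-4-benzyl-3-[(E)-2,5-dimethyl-1-(trimethylsilyloxy)hexa-1,4-dien-1-yl]oxazolidin-2-one, via vinylcopper 9 (not isolated), via lithium enolate 10 (not isolated)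
Conditions: 8, CuBr·SMe2, Et2O, −30 °C; then 7, −30 to −10 °C; then tBuOOH/nBuLi (LiOOtBu), THF, −78 °C; then TMSCl, −78 °C to rt
Reagents that add atoms: tert-butyl hydroperoxide, CC(C)(C)OO; chlorotrimethylsilane, C[Si](C)(C)Cl
Why: Carbamate-directed syn-carbocupration puts copper on the nitrogen-bearing carbon cis to the new methyl group, oxenoid oxidation of the alkenylcopper by the lithium peroxide replaces copper by oxygen with retention, and O-silylation of the fully substituted amide enolate should give only the E ketene aminal (oxygen cis to methyl, nitrogen cis to prenyl).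

**Ring B arm**

Step 5
Reactants: 12 phloroglucinol; 13 isobutyryl chloride
Product: 14 2-methyl-1-(2,4,6-trihydroxyphenyl)propan-1-one
Conditions: AlCl3 (3.5 equiv), CH2Cl2/MeNO2, 0 to 40 °C
Reagents that add atoms: none
Why: Friedel–Crafts acylation of the symmetrical triphenol gives a single ketone, and complexation of that ketone by AlCl3 deactivates the ring against a second acylation.

Step 6
Reactants: 14 2-methyl-1-(2,4,6-trihydroxyphenyl)propan-1-one; 15 3-methylbut-2-enal
Product: 16 1-(5,7-dihydroxy-2,2-dimethyl-2H-chromen-6-yl)-2-methylpropan-1-one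
Conditions: 15 (1.2 equiv), pyridine, 110 °C
Reagents that add atoms: none
Why: Amine-mediated chromenylation (condensation at the ring carbon between two hydroxyls, dehydration to an ortho-quinone methide, oxa-6π electrocyclisation) should close the pyran through the non-chelated hydroxyl para to the acyl group, giving the 6-acyl-5,7-dihydroxy isomer as the main product.

Step 7
Reactants: 16 1-(5,7-dihydroxy-2,2-dimethyl-2H-chromen-6-yl)-2-methylpropan-1-one
Product: 17 1-(5,7-dihydroxy-8-iodo-2,2-dimethyl-2H-chromen-6-yl)-2-methylpropan-1-one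
Conditions: NIS (1.05 equiv), CH2Cl2, 0 °C, dark
Reagents that add atoms: N-iodosuccinimide, O=C1CCC(=O)N1I
Why: Electrophilic aromatic iodination should occur at C8, the only free position of the highly activated ring, faster than any addition to the chromene alkene.

Step 8
Reactants: 17 1-(5,7-dihydroxy-8-iodo-2,2-dimethyl-2H-chromen-6-yl)-2-methylpropan-1-one
Product: 18 1-[5,7-bis(tert-butyldimethylsilyloxy)-8-iodo-2,2-dimethyl-2H-chromen-6-yl]-2-methylpropan-1-one
Conditions: TBSOTf (3 equiv), 2,6-lutidine, CH2Cl2, 0 °C to rt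
Reagents that add atoms: tert-butyldimethylsilyl trifluoromethanesulfonate, CC(C)(C)[Si](C)(C)OS(=O)(=O)C(F)(F)F
Why: O-Silylation with the silyl triflate is forceful enough for both hindered, hydrogen-bonded phenols, while the hindered pyridine base does not enolise the aryl ketone.

Step 9
Reactants: 18 1-[5,7-bis(tert-butyldimethylsilyloxy)-8-iodo-2,2-dimethyl-2H-chromen-6-yl]-2-methylpropan-1-one; 19 allyl alcohol
Product: 20 3-[5,7-bis(tert-butyldimethylsilyloxy)-2,2-dimethyl-6-(2-methylpropanoyl)-2H-chromen-8-yl]propanal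
Conditions: 19 (3 equiv), Pd(OAc)2 (10 mol%), Bu4NCl, NaHCO3, DMF, 50 °C
Reagents that add atoms: none
Why: In this Heck reaction under ligand-free phase-transfer conditions the arylpalladium species adds to the terminal carbon of allyl alcohol and β-hydride elimination toward the carbinol carbon delivers the 3-arylpropanal, the cis-disubstituted chromene alkene being a far poorer acceptor than the terminal alkene used in excess.

**Key step and endgame**

Step 10
Reactants: 11 (S)-4-benzyl-3-[(E)-2,5-dimethyl-1-(trimethylsilyloxy)hexa-1,4-dien-1-yl]oxazolidin-2-one; 20 3-[5,7-bis(tert-butyldimethylsilyloxy)-2,2-dimethyl-6-(2-methylpropanoyl)-2H-chromen-8-yl]propanal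
Product: 21 (S)-4-benzyl-3-[(2R,3S)-5-ArTBS-3-hydroxy-2-methyl-2-(3-methylbut-2-en-1-yl)pentanoyl]oxazolidin-2-one
Conditions: 20, TiCl4 (1.1 equiv), CH2Cl2, −78 °C; then 11 (1.3 equiv), −78 °C; aq. NaHCO3
Reagents that add atoms: none
Why: TiCl4 activates the aldehyde of 20 and the fully substituted carbon of 11 attacks it through an open, acyclic transition state, the trimethylsilyl group being lost to chloride so that aqueous work-up frees the β-hydroxy imide. The closest known reaction type is the Mukaiyama aldol of stereodefined β,β-disubstituted silyl ketene aminals of oxazolidinone imides with aliphatic aldehydes, which gives acyclic all-carbon quaternary centres. No ring is closed: the single new skeletal bond is C1–C2 of the future ring A. The quaternary centre C1 is controlled jointly by the E geometry of 11, which fixes where methyl and prenyl lie, and by the benzyl group of the oxazolidinone, which is twisted out of the enol plane and blocks one face so that the aldehyde enters on the other and the R configuration results; the carbinol centre follows from the antiperiplanar arrangement in the open transition state and is destroyed in step 11, so both epimers are usable. The step needs facial selectivity at the nucleophile, secured by the auxiliary, and chemoselectivity for the aldehyde over the aryl ketone and the acid-sensitive chromene, secured by the two flanking silyloxy groups that shield the ketone and by precomplexing one equivalent of TiCl4 with the aldehyde at −78 °C.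

Step 11
Reactants: 21 (S)-4-benzyl-3-[(2R,3S)-5-ArTBS-3-hydroxy-2-methyl-2-(3-methylbut-2-en-1-yl)pentanoyl]oxazolidin-2-one
Product: 22 (S)-4-benzyl-3-[(R)-5-ArTBS-2-methyl-2-(3-methylbut-2-en-1-yl)-3-oxopentanoyl]oxazolidin-2-one
Conditions: Dess–Martin periodinane, CH2Cl2, 0 °C to rt
Reagents that add atoms: none
Why: Dess–Martin oxidation converts the hindered secondary carbinol into the ketone under near-neutral conditions that avoid retro-aldol cleavage, and the quaternary α-carbon bears no hydrogen and cannot epimerise.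

Step 12
Reactants: 22 (S)-4-benzyl-3-[(R)-5-ArTBS-2-methyl-2-(3-methylbut-2-en-1-yl)-3-oxopentanoyl]oxazolidin-2-one; 23 1-acetyl-1H-benzotriazole
Product: 24 (S)-4-benzyl-3-[(2R)-4-(ArTBS-methyl)-2-methyl-2-(3-methylbut-2-en-1-yl)-3,5-dioxohexanoyl]oxazolidin-2-one (C4 epimers and enol forms)
Conditions: MgBr2·OEt2 (2.5 equiv), iPr2NEt, 23 (1.5 equiv), CH2Cl2, rt
Reagents that add atoms: none
Why: Soft enolisation followed by C-acylation (crossed Claisen-type acylation with an N-acylbenzotriazole) should work because magnesium chelation of the β-keto imide acidifies its single α-CH2 group (C3), and the new C3 centre, formed as a mixture of epimers and enol forms, becomes sp2 in ring A.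

Step 13
Reactants: 24 (S)-4-benzyl-3-[(2R)-4-(ArTBS-methyl)-2-methyl-2-(3-methylbut-2-en-1-yl)-3,5-dioxohexanoyl]oxazolidin-2-one
Product: 25 (S)-2-(ArTBS-methyl)-3,5-dihydroxy-4-methyl-4-(3-methylbut-2-en-1-yl)cyclohexa-2,5-dien-1-one (same spatial arrangement at C1 as in 21; the descriptor changes with the substituent priorities)
Conditions: LiN(iPr)2 (3.2 equiv), THF, −78 to 0 °C; aq. NH4Cl
Reagents that add atoms: none
Why: In this Dieckmann-type cyclisation through the 1,3-diketone dianion the terminal methyl carbanion (C5) attacks the imide carbonyl (C6) in a 6-exo-trig closure and expels the oxazolidinone anion, the non-nucleophilic amide base avoiding retro-Claisen cleavage at the quaternary carbon and the stabilised trione enolate driving the reaction.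

Step 14
Reactants: 25 (S)-2-(ArTBS-methyl)-3,5-dihydroxy-4-methyl-4-(3-methylbut-2-en-1-yl)cyclohexa-2,5-dien-1-one; 13 isobutyryl chloride
Product: 27 (R)-2-(ArTBS-methyl)-3,5-dihydroxy-4-methyl-4-(3-methylbut-2-en-1-yl)-6-(2-methylpropanoyl)cyclohexa-2,5-dien-1-one, via enol isobutyrate 26 (not isolated)
Conditions: 13 (1.1 equiv), Et3N, CH2Cl2, 0 °C; then DMAP (20 mol%), rt
Reagents that add atoms: none
Why: O-Acylation of the enolised trione followed by DMAP-mediated 1,3-acyl shift from oxygen to carbon (the standard route to 2-acylcyclohexane-1,3-diones) should deliver the isobutyryl group to C5, the only ring carbon where the product can re-enolise into a chelated triketone, whereas acylation at the substituted C3 would be reversible.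

Step 15
Reactants: 27 (R)-2-(ArTBS-methyl)-3,5-dihydroxy-4-methyl-4-(3-methylbut-2-en-1-yl)-6-(2-methylpropanoyl)cyclohexa-2,5-dien-1-one
Product: 28 (R)-2-{[5,7-dihydroxy-2,2-dimethyl-6-(2-methylpropanoyl)-2H-chromen-8-yl]methyl}-3,5-dihydroxy-4-methyl-4-(3-methylbut-2-en-1-yl)-6-(2-methylpropanoyl)cyclohexa-2,5-dien-1-one (CNP0319758.1)
Conditions: TBAF (2.5 equiv), AcOH (2.5 equiv), THF, 0 °C
Reagents that add atoms: none
Why: Fluoride-mediated desilylation cleaves both aryl silyl ethers, and acetic acid buffering keeps the phenols and the acidic triketone protonated so that the methylene bridge between two enolisable rings is not fragmented.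

**Compound list**

1 | ethynyltrimethylsilane | C#C[Si](C)(C)C | starting material
2 | prenyl bromide (1-bromo-3-methylbut-2-ene) | CC(C)=CCBr | starting material
3 | [(trimethylsilyl)ethynyl]magnesium bromide | C[Si](C)(C)C#C[Mg]Br | intermediate (not isolated)
4 | trimethyl(5-methylhex-4-en-1-yn-1-yl)silane | CC(C)=CCC#C[Si](C)(C)C | intermediate
5 | 1-bromo-5-methylhex-4-en-1-yne | CC(C)=CCC#CBr | intermediate
6 | (S)-4-benzyloxazolidin-2-one | O=C1N[C@@H](Cc2ccccc2)CO1 | starting material
7 | (S)-4-benzyl-3-(5-methylhex-4-en-1-yn-1-yl)oxazolidin-2-one | CC(C)=CCC#CN1[C@@H](Cc2ccccc2)COC1=O | intermediate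
8 | methylmagnesium bromide | C[Mg]Br | starting material
9 | {(E)-1-[(S)-4-benzyl-2-oxooxazolidin-3-yl]-2,5-dimethylhexa-1,4-dien-1-yl}copper (copper cis to methyl) | C/C(CC=C(C)C)=C(\[Cu])N1[C@@H](Cc2ccccc2)COC1=O | intermediate (not isolated)
10 | lithium (E)-1-[(S)-4-benzyl-2-oxooxazolidin-3-yl]-2,5-dimethylhexa-1,4-dien-1-olate (metal enolate drawn as its lithium salt) | C/C(CC=C(C)C)=C(\[O-])N1[C@@H](Cc2ccccc2)COC1=O.[Li+] | intermediate (not isolated)
11 | (S)-4-benzyl-3-[(E)-2,5-dimethyl-1-(trimethylsilyloxy)hexa-1,4-dien-1-yl]oxazolidin-2-one (oxygen cis to methyl) | C/C(CC=C(C)C)=C(\O[Si](C)(C)C)N1[C@@H](Cc2ccccc2)COC1=O | intermediate (key-step precursor)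
12 | phloroglucinol | Oc1cc(O)cc(O)c1 | starting material
13 | isobutyryl chloride | CC(C)C(Cl)=O | starting material
14 | 2-methyl-1-(2,4,6-trihydroxyphenyl)propan-1-one | CC(C)C(=O)c1c(O)cc(O)cc1O | intermediate
15 | 3-methylbut-2-enal | CC(C)=CC=O | starting material
16 | 1-(5,7-dihydroxy-2,2-dimethyl-2H-chromen-6-yl)-2-methylpropan-1-one | CC(C)C(=O)c1c(O)cc2OC(C)(C)C=Cc2c1O | intermediate
17 | 1-(5,7-dihydroxy-8-iodo-2,2-dimethyl-2H-chromen-6-yl)-2-methylpropan-1-one | CC(C)C(=O)c1c(O)c(I)c2OC(C)(C)C=Cc2c1O | intermediate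
18 | 1-[5,7-bis(tert-butyldimethylsilyloxy)-8-iodo-2,2-dimethyl-2H-chromen-6-yl]-2-methylpropan-1-one | CC(C)C(=O)c1c(O[Si](C)(C)C(C)(C)C)c(I)c2OC(C)(C)C=Cc2c1O[Si](C)(C)C(C)(C)C | intermediate
19 | allyl alcohol | C=CCO | starting material
20 | 3-[5,7-bis(tert-butyldimethylsilyloxy)-2,2-dimethyl-6-(2-methylpropanoyl)-2H-chromen-8-yl]propanal | O=CCCc1c(O[Si](C)(C)C(C)(C)C)c(C(=O)C(C)C)c(O[Si](C)(C)C(C)(C)C)c2c1OC(C)(C)C=C2 | intermediate (key-step precursor)
21 | (S)-4-benzyl-3-[(2R,3S)-5-ArTBS-3-hydroxy-2-methyl-2-(3-methylbut-2-en-1-yl)pentanoyl]oxazolidin-2-one | CC(C)=CC[C@](C(=O)N1[C@@H](Cc2ccccc2)COC1=O)(C)[C@@H](O)CCc1c(O[Si](C)(C)C(C)(C)C)c(C(=O)C(C)C)c(O[Si](C)(C)C(C)(C)C)c2c1OC(C)(C)C=C2 | intermediate (key-step product)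
22 | (S)-4-benzyl-3-[(R)-5-ArTBS-2-methyl-2-(3-methylbut-2-en-1-yl)-3-oxopentanoyl]oxazolidin-2-one | CC(C)=CC[C@](C(=O)N1[C@@H](Cc2ccccc2)COC1=O)(C)C(=O)CCc1c(O[Si](C)(C)C(C)(C)C)c(C(=O)C(C)C)c(O[Si](C)(C)C(C)(C)C)c2c1OC(C)(C)C=C2 | intermediate
23 | 1-acetyl-1H-benzotriazole | CC(=O)n1nnc2ccccc12 | starting material
24 | (S)-4-benzyl-3-[(2R)-4-(ArTBS-methyl)-2-methyl-2-(3-methylbut-2-en-1-yl)-3,5-dioxohexanoyl]oxazolidin-2-one (C4 undefined) | CC(C)=CC[C@](C(=O)N1[C@@H](Cc2ccccc2)COC1=O)(C)C(=O)C(C(C)=O)Cc1c(O[Si](C)(C)C(C)(C)C)c(C(=O)C(C)C)c(O[Si](C)(C)C(C)(C)C)c2c1OC(C)(C)C=C2 | intermediate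
25 | (S)-2-(ArTBS-methyl)-3,5-dihydroxy-4-methyl-4-(3-methylbut-2-en-1-yl)cyclohexa-2,5-dien-1-one | CC(C)=CC[C@]1(C)C(O)=C(Cc2c(O[Si](C)(C)C(C)(C)C)c(C(=O)C(C)C)c(O[Si](C)(C)C(C)(C)C)c3c2OC(C)(C)C=C3)C(=O)C=C1O | intermediate
26 | enol isobutyrate of 25 (one of the regioisomeric O-acyl enols, drawn on the C6 oxygen) | CC(C)=CC[C@]1(C)C(O)=C(Cc2c(O[Si](C)(C)C(C)(C)C)c(C(=O)C(C)C)c(O[Si](C)(C)C(C)(C)C)c3c2OC(C)(C)C=C3)C(=O)C=C1OC(=O)C(C)C | intermediate (not isolated)
27 | (R)-2-(ArTBS-methyl)-3,5-dihydroxy-4-methyl-4-(3-methylbut-2-en-1-yl)-6-(2-methylpropanoyl)cyclohexa-2,5-dien-1-one | CC(C)=CC[C@]1(C)C(O)=C(Cc2c(O[Si](C)(C)C(C)(C)C)c(C(=O)C(C)C)c(O[Si](C)(C)C(C)(C)C)c3c2OC(C)(C)C=C3)C(=O)C(C(=O)C(C)C)=C1O | intermediate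
28 | (R)-2-{[5,7-dihydroxy-2,2-dimethyl-6-(2-methylpropanoyl)-2H-chromen-8-yl]methyl}-3,5-dihydroxy-4-methyl-4-(3-methylbut-2-en-1-yl)-6-(2-methylpropanoyl)cyclohexa-2,5-dien-1-one | CC(C)=CC[C@]1(C)C(O)=C(Cc2c(O)c(C(=O)C(C)C)c(O)c3c2OC(C)(C)C=C3)C(=O)C(C(=O)C(C)C)=C1O | target

**Totals**

Total step count: 15. Longest linear sequence: 11 steps (steps 5–15, from phloroglucinol); the ketene aminal arm (steps 1–4) joins at step 10.

**Steps most likely to fail**

1. Step 10. The aldehyde may approach the ketene aminal with poor facial discrimination in the open transition state, or TiCl4 may ionise the chromene C–O bond or strip an aryl silyl ether before the C–C bond forms. Fallback: replace the Lewis-acid aldol by the aldol of the metal enolate itself. Setting out from ynamide 7, carbocupration and oxidation as in step 4 give enolate 10, which is not silylated but treated directly with aldehyde 20 at −78 °C. It should react through a closed, chair-like six-membered transition state under Lewis-acid-free conditions, with the same E geometry and the same auxiliary fixing C1. The carbinol configuration is again irrelevant, and the route is rejoined at 21 (new compound: none F0).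

2. Step 13. The dianion may fail to acylate the hindered imide carbonyl next to the quaternary carbon, enol oxygen may acylate instead of carbon, or the strong base may move a silyl group on ring B. Fallback: exchange the acyl leaving group before ring A is assembled. Setting out from 21, LiSEt (from EtSH and nBuLi, THF, 0 °C) should displace the auxiliary to give hydroxy thioester F1. Dess–Martin oxidation should then give keto thioester F2, and the soft-enolisation acetylation with 23 (MgBr2·OEt2, iPr2NEt) should give diketo thioester F3. The slimmer and more electrophilic thioester should then undergo the Dieckmann closure with LiN(iPr)2 in THF at −78 to 0 °C with loss of ethanethiol, coming back to the route at 25.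

3. Step 9. Oxidative addition and insertion may be slow at the doubly ortho-substituted, electron-rich iodide, the chromene alkene may insert competitively, or a silyl ether may be lost in warm basic DMF. Fallback: replace the Heck reaction by cross-coupling with a masked homoenolate. Setting out from 18, Negishi coupling with [2-(1,3-dioxolan-2-yl)ethyl]zinc bromide (Pd(OAc)2, SPhos, THF, 50 °C) should give acetal F4. Hydrolysis of the dioxolane (1 M HCl, THF, rt) then comes back to the route at 20.

**Further compounds**

F0 | step 10 | none | none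
F1 | step 13 | S-ethyl (2R,3S)-5-ArTBS-3-hydroxy-2-methyl-2-(3-methylbut-2-en-1-yl)pentanethioate | CC(C)=CC[C@](C(=O)SCC)(C)[C@@H](O)CCc1c(O[Si](C)(C)C(C)(C)C)c(C(=O)C(C)C)c(O[Si](C)(C)C(C)(C)C)c2c1OC(C)(C)C=C2
F2 | step 13 | S-ethyl (R)-5-ArTBS-2-methyl-2-(3-methylbut-2-en-1-yl)-3-oxopentanethioate | CC(C)=CC[C@](C(=O)SCC)(C)C(=O)CCc1c(O[Si](C)(C)C(C)(C)C)c(C(=O)C(C)C)c(O[Si](C)(C)C(C)(C)C)c2c1OC(C)(C)C=C2
F3 | step 13 | S-ethyl (2R)-4-(ArTBS-methyl)-2-methyl-2-(3-methylbut-2-en-1-yl)-3,5-dioxohexanethioate (C4 undefined) | CC(C)=CC[C@](C(=O)SCC)(C)C(=O)C(C(C)=O)Cc1c(O[Si](C)(C)C(C)(C)C)c(C(=O)C(C)C)c(O[Si](C)(C)C(C)(C)C)c2c1OC(C)(C)C=C2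
F4 | step 9 | 1-{5,7-bis(tert-butyldimethylsilyloxy)-8-[2-(1,3-dioxolan-2-yl)ethyl]-2,2-dimethyl-2H-chromen-6-yl}-2-methylpropan-1-one | CC(C)C(=O)c1c(O[Si](C)(C)C(C)(C)C)c(CCC2OCCO2)c2OC(C)(C)C=Cc2c1O[Si](C)(C)C(C)(C)C
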